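**Strategy**

The cyclohexene ring (C1' acyl, C2' prenyl, C3' methyl, C6' phenyl) is cut at C1'–C6' and C2'–C3'. C1' lies between the benzofuranyl ketone carbon and C2', so it is the central carbon of a 1,3-diketone; C6' is β to C4' through C5', so C3'–C6' derive from ethyl styryl ketone. A chiral primary amine joins these achiral fragments in one operation: Michael addition sets C6', aldol condensation closes the ring as a cyclohexenone, and C1' settles trans to phenyl. The precursor is a 1-(benzofuran-7-yl)pentane-1,3-dione carrying a MOM-protected phenol and a silyl-protected C5 hydroxyl. Reductive alkene transposition later sets C2'.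

Key step: step 6

Assumption: the quinine-derived amine is taken to direct the diketone to the Si face of C6'; if a trial run shows the opposite sense, its quinidine-derived pseudoenantiomer is used in the same way.

**Route**

Step 1
Reactants: 1 1-(2,6-dihydroxy-4-methoxyphenyl)ethan-1-one; 2 2-bromo-1,1-diethoxyethane
Product: 3 1-[2-(2,2-diethoxyethoxy)-6-hydroxy-4-methoxyphenyl]ethan-1-one
Conditions: K2CO3, KI (cat.), DMF, 100 °C
Reagents that add atoms: none
Why: Williamson ether synthesis in which only one of the two phenols can be chelated to the acetyl carbonyl at a time, so after the first alkylation the remaining hydroxyl is locked in a hydrogen bond and the reaction should stop at the mono-ether.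

Step 2
Reactants: 3 1-[2-(2,2-diethoxyethoxy)-6-hydroxy-4-methoxyphenyl]ethan-1-one
Product: 4 1-(6-hydroxy-4-methoxy-1-benzofuran-7-yl)ethan-1-one
Conditions: Amberlyst-15, toluene, 110 °C
Reagents that add atoms: none
Why: Acid-catalysed cyclodehydration of an aryloxyacetaldehyde acetal (intramolecular Friedel–Crafts attack on the oxocarbenium ion, then loss of the second ethanol), in which the only free position ortho to the ether oxygen is activated by the ortho methoxy and para hydroxyl groups, so the furan ring can close in one sense only.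

Step 3
Reactants: 4 1-(6-hydroxy-4-methoxy-1-benzofuran-7-yl)ethan-1-one
Product: 5 1-[4-methoxy-6-(methoxymethoxy)-1-benzofuran-7-yl]ethan-1-one
Conditions: NaH, MOMCl, DMF, 0 → 25 °C
Reagents that add atoms: chloromethyl methyl ether (MOMCl), COCCl
Why: O-alkylation of the sodium phenoxide (Williamson-type MOM protection), where the strong base breaks the hydrogen bond to the acetyl group and the masked phenol can no longer cyclise to a chromone once the 1,3-diketone is in place.

Step 4
Reactants: 6 methyl 3-hydroxypropanoate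
Product: 7 methyl 3-[(tert-butyldiphenylsilyl)oxy]propanoate
Conditions: TBDPSCl, imidazole, CH2Cl2, 0 → 25 °C
Reagents that add atoms: tert-butyl(chloro)diphenylsilane (TBDPSCl), CC(C)(C)[Si](Cl)(c1ccccc1)c1ccccc1
Why: Imidazole-mediated silylation of a primary alcohol, chosen because it needs no strong base on a β-hydroxy ester, the bulky silyl ether resists the acids of steps 6 and 7, and its later removal by fluoride needs no oxidant near the electron-rich benzofuran.

Step 5
Reactants: 5 1-[4-methoxy-6-(methoxymethoxy)-1-benzofuran-7-yl]ethan-1-one; 7 methyl 3-[(tert-butyldiphenylsilyl)oxy]propanoate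
Product: 8 5-[(tert-butyldiphenylsilyl)oxy]-1-[4-methoxy-6-(methoxymethoxy)-1-benzofuran-7-yl]pentane-1,3-dione
Conditions: LiN(SiMe3)2 (2.2 equiv), THF, −78 °C; then 7, −78 → 0 °C; NH4Cl (aq.)
Reagents that add atoms: none
Why: Crossed Claisen condensation in which the preformed lithium enolate of the methyl ketone is acylated by the ester at low temperature, the second equivalent of base stores the product as its stable diketonate, and the ketone enolate is too weak a base to cause β-elimination of the silyloxy group.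

Step 6
Reactants: 8 5-[(tert-butyldiphenylsilyl)oxy]-1-[4-methoxy-6-(methoxymethoxy)-1-benzofuran-7-yl]pentane-1,3-dione; 9 (E)-1-phenylpent-1-en-3-one
Product: 12 (4S,5R)-3-{2-[(tert-butyldiphenylsilyl)oxy]ethyl}-4-[4-methoxy-6-(methoxymethoxy)-1-benzofuran-7-carbonyl]-2-methyl-5-phenylcyclohex-2-en-1-one, via Michael adduct 10 (not isolated), via ketol 11 (not isolated)
Conditions: 9 (1.5 equiv), 9-amino-9-deoxy-epi-quinine (20 mol %), PhCO2H (40 mol %), toluene, 25 °C, then 50 °C
Reagents that add atoms: none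
Why: The amine condenses with enone 9 to an iminium ion, and the enol of diketone 8 adds through C1' to the Si face of C6', the other face being screened by the protonated cinchona scaffold, so C6' (R) is set under catalyst control and Michael adduct 10 results. The same primary amine then converts the ethyl ketone into its enamine, whose C3' attacks the C2' carbonyl in a 6-(enolendo)-exo-trig aldol closure to ketol 11, and loss of water gives the C2'=C3' enone. The closest known reaction type is the primary-amine-catalysed Michael addition of 1,3-dicarbonyl compounds to β-aryl enones followed by aldol condensation, that is an organocatalytic Robinson annulation. C1' remains acidic (α to the aryl ketone, γ to the enone) and should equilibrate to the arrangement trans to the C6' phenyl group, so it is under thermodynamic control. The step needs regioselective ring closure, which the substrate secures because the aryl ketone is flanked by the MOM ether and the furan oxygen and is too shielded to accept the enamine, while the isolated ethyl ketone forms an enamine more readily than the side-chain methylene of the enolised 1,3-diketone.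

Step 7
Reactants: 12 (4S,5R)-3-{2-[(tert-butyldiphenylsilyl)oxy]ethyl}-4-[4-methoxy-6-(methoxymethoxy)-1-benzofuran-7-carbonyl]-2-methyl-5-phenylcyclohex-2-en-1-one
Product: 13 N'-[(4S,5R)-3-{2-[(tert-butyldiphenylsilyl)oxy]ethyl}-4-[4-methoxy-6-(methoxymethoxy)-1-benzofuran-7-carbonyl]-2-methyl-5-phenylcyclohex-2-en-1-ylidene]-4-methylbenzene-1-sulfonohydrazide
Conditions: TsNHNH2, AcOH (cat.), EtOH, 60 °C
Reagents that add atoms: 4-methylbenzenesulfonohydrazide (TsNHNH2), Cc1ccc(cc1)S(=O)(=O)NN
Why: Hydrazone condensation at the ring ketone, the only accessible carbonyl, since the aryl ketone is shielded by its two ortho substituents and the branched C1', so the stereocenters are not touched.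

Step 8
Reactants: 13 N'-[(4S,5R)-3-{2-[(tert-butyldiphenylsilyl)oxy]ethyl}-4-[4-methoxy-6-(methoxymethoxy)-1-benzofuran-7-carbonyl]-2-methyl-5-phenylcyclohex-2-en-1-ylidene]-4-methylbenzene-1-sulfonohydrazide
Product: 16 {(1R,2S,6R)-2-{2-[(tert-butyldiphenylsilyl)oxy]ethyl}-3-methyl-6-phenylcyclohex-3-en-1-yl}[4-methoxy-6-(methoxymethoxy)-1-benzofuran-7-yl]methanone, via allylic tosylhydrazine 14 (not isolated), via allylic diazene 15 (not isolated)
Conditions: catecholborane, CHCl3, 0 °C; then NaOAc·3H2O, 60 °C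
Reagents that add atoms: none
Why: Alkene-transposing reduction of an α,β-unsaturated tosylhydrazone, in which hydride should enter C4' anti to the C6' phenyl group, acetate releases sulfinate to give the allylic diazene with nitrogen on the phenyl face, and the suprafacial retro-ene loss of N2 hands hydrogen to C2' on that face, which sets C2' (S, side chain trans to phenyl and cis to the acyl group) and moves the double bond to C3'=C4'.

Step 9
Reactants: 16 {(1R,2S,6R)-2-{2-[(tert-butyldiphenylsilyl)oxy]ethyl}-3-methyl-6-phenylcyclohex-3-en-1-yl}[4-methoxy-6-(methoxymethoxy)-1-benzofuran-7-yl]methanone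
Product: 17 [(1R,2S,6R)-2-(2-hydroxyethyl)-3-methyl-6-phenylcyclohex-3-en-1-yl][4-methoxy-6-(methoxymethoxy)-1-benzofuran-7-yl]methanone
Conditions: Bu4NF, AcOH, THF, 0 → 25 °C
Reagents that add atoms: none
Why: Fluoride-mediated desilylation driven by the strong Si–F bond, with acetic acid buffering so that C1' is not epimerised and with the MOM ether and both alkenes inert.

Step 10
Reactants: 17 [(1R,2S,6R)-2-(2-hydroxyethyl)-3-methyl-6-phenylcyclohex-3-en-1-yl][4-methoxy-6-(methoxymethoxy)-1-benzofuran-7-yl]methanone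
Product: 18 [(1R,2S,6R)-3-methyl-2-(2-oxoethyl)-6-phenylcyclohex-3-en-1-yl][4-methoxy-6-(methoxymethoxy)-1-benzofuran-7-yl]methanone
Conditions: Dess–Martin periodinane, CH2Cl2, 0 → 25 °C
Reagents that add atoms: none
Why: Dess–Martin oxidation of the primary alcohol under near-neutral conditions, where any hemiketal with the neighbouring hindered ketone is in equilibrium with the open hydroxy ketone that is consumed, and no stereocenter lies α to the new aldehyde.

Step 11
Reactants: 18 [(1R,2S,6R)-3-methyl-2-(2-oxoethyl)-6-phenylcyclohex-3-en-1-yl][4-methoxy-6-(methoxymethoxy)-1-benzofuran-7-yl]methanone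
Product: 19 [4-methoxy-6-(methoxymethoxy)-1-benzofuran-7-yl][(1R,2S,6R)-3-methyl-2-(3-methylbut-2-en-1-yl)-6-phenylcyclohex-3-en-1-yl]methanone
Conditions: i-PrPPh3I, n-BuLi, THF, 0 °C; then 18, −78 → 25 °C
Reagents that add atoms: isopropyltriphenylphosphonium iodide, CC(C)[P+](c1ccccc1)(c1ccccc1)c1ccccc1.[I-] (used as its ylide)
Why: Wittig olefination with the non-stabilised isopropylidene ylide, which should add to the unhindered aldehyde far faster than it attacks or enolises the shielded aryl ketone, and which gives a symmetrically substituted alkene without a geometry issue.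

Step 12
Reactants: 19 [4-methoxy-6-(methoxymethoxy)-1-benzofuran-7-yl][(1R,2S,6R)-3-methyl-2-(3-methylbut-2-en-1-yl)-6-phenylcyclohex-3-en-1-yl]methanone
Product: 20 (6-hydroxy-4-methoxy-1-benzofuran-7-yl)[(1R,2S,6R)-3-methyl-2-(3-methylbut-2-en-1-yl)-6-phenylcyclohex-3-en-1-yl]methanone
Conditions: HCl (2 M aq.), MeOH, 40 °C
Reagents that add atoms: none
Why: Acid-catalysed acetal methanolysis of the MOM ether, assisted by the ortho carbonyl group, under dilute acid that should leave the two trisubstituted alkenes, the benzofuran and the stereocenters untouched.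

**Compound list**

1 | 1-(2,6-dihydroxy-4-methoxyphenyl)ethan-1-one | CC(=O)c1c(O)cc(OC)cc1O | starting material
2 | 2-bromo-1,1-diethoxyethane | CCOC(CBr)OCC | starting material
3 | 1-[2-(2,2-diethoxyethoxy)-6-hydroxy-4-methoxyphenyl]ethan-1-one | CCOC(COc1cc(OC)cc(O)c1C(C)=O)OCC | intermediate
4 | 1-(6-hydroxy-4-methoxy-1-benzofuran-7-yl)ethan-1-one | COc1cc(O)c(C(C)=O)c2occc12 | intermediate
5 | 1-[4-methoxy-6-(methoxymethoxy)-1-benzofuran-7-yl]ethan-1-one | COCOc1cc(OC)c2ccoc2c1C(C)=O | intermediate
6 | methyl 3-hydroxypropanoate | COC(=O)CCO | starting material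
7 | methyl 3-[(tert-butyldiphenylsilyl)oxy]propanoate | COC(=O)CCO[Si](c1ccccc1)(c1ccccc1)C(C)(C)C | intermediate
8 | 5-[(tert-butyldiphenylsilyl)oxy]-1-[4-methoxy-6-(methoxymethoxy)-1-benzofuran-7-yl]pentane-1,3-dione | COCOc1cc(OC)c2ccoc2c1C(=O)CC(=O)CCO[Si](c1ccccc1)(c1ccccc1)C(C)(C)C | intermediate
9 | (E)-1-phenylpent-1-en-3-one | CCC(=O)/C=C/c1ccccc1 | starting material
10 | (5R)-1-[(tert-butyldiphenylsilyl)oxy]-4-[4-methoxy-6-(methoxymethoxy)-1-benzofuran-7-carbonyl]-5-phenylnonane-3,7-dione (Michael adduct, C4 epimers) | CCC(=O)C[C@H](C(C(=O)CCO[Si](c1ccccc1)(c1ccccc1)C(C)(C)C)C(=O)c1c(OCOC)cc(OC)c2ccoc12)c1ccccc1 | intermediate (not isolated)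
11 | (5R)-3-{2-[(tert-butyldiphenylsilyl)oxy]ethyl}-3-hydroxy-4-[4-methoxy-6-(methoxymethoxy)-1-benzofuran-7-carbonyl]-2-methyl-5-phenylcyclohexan-1-one (ketol, C2, C3 and C4 not defined) | COCOc1cc(OC)c2ccoc2c1C(=O)C1C(O)(CCO[Si](c2ccccc2)(c2ccccc2)C(C)(C)C)C(C)C(=O)C[C@H]1c1ccccc1 | intermediate (not isolated)
12 | (4S,5R)-3-{2-[(tert-butyldiphenylsilyl)oxy]ethyl}-4-[4-methoxy-6-(methoxymethoxy)-1-benzofuran-7-carbonyl]-2-methyl-5-phenylcyclohex-2-en-1-one | COCOc1cc(OC)c2ccoc2c1C(=O)[C@@H]1C(CCO[Si](c2ccccc2)(c2ccccc2)C(C)(C)C)=C(C)C(=O)C[C@H]1c1ccccc1 | intermediate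
13 | N'-[(4S,5R)-3-{2-[(tert-butyldiphenylsilyl)oxy]ethyl}-4-[4-methoxy-6-(methoxymethoxy)-1-benzofuran-7-carbonyl]-2-methyl-5-phenylcyclohex-2-en-1-ylidene]-4-methylbenzene-1-sulfonohydrazide (C=N geometry not assigned) | COCOc1cc(OC)c2ccoc2c1C(=O)[C@@H]1C(CCO[Si](c2ccccc2)(c2ccccc2)C(C)(C)C)=C(C)C(=NNS(=O)(=O)c2ccc(C)cc2)C[C@H]1c1ccccc1 | intermediate
14 | N'-[(1S,4S,5R)-3-{2-[(tert-butyldiphenylsilyl)oxy]ethyl}-4-[4-methoxy-6-(methoxymethoxy)-1-benzofuran-7-carbonyl]-2-methyl-5-phenylcyclohex-2-en-1-yl]-4-methylbenzene-1-sulfonohydrazide (allylic tosylhydrazine, nitrogen on the phenyl face, N-borylated in the flask) | COCOc1cc(OC)c2ccoc2c1C(=O)[C@@H]1C(CCO[Si](c2ccccc2)(c2ccccc2)C(C)(C)C)=C(C)[C@@H](NNS(=O)(=O)c2ccc(C)cc2)C[C@H]1c1ccccc1 | intermediate (not isolated)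
15 | [(1S,4S,5R)-3-{2-[(tert-butyldiphenylsilyl)oxy]ethyl}-4-[4-methoxy-6-(methoxymethoxy)-1-benzofuran-7-carbonyl]-2-methyl-5-phenylcyclohex-2-en-1-yl]diazene (allylic diazene) | COCOc1cc(OC)c2ccoc2c1C(=O)[C@@H]1C(CCO[Si](c2ccccc2)(c2ccccc2)C(C)(C)C)=C(C)[C@@H](N=N)C[C@H]1c1ccccc1 | intermediate (not isolated)
16 | {(1R,2S,6R)-2-{2-[(tert-butyldiphenylsilyl)oxy]ethyl}-3-methyl-6-phenylcyclohex-3-en-1-yl}[4-methoxy-6-(methoxymethoxy)-1-benzofuran-7-yl]methanone | COCOc1cc(OC)c2ccoc2c1C(=O)[C@@H]1[C@H](CCO[Si](c2ccccc2)(c2ccccc2)C(C)(C)C)C(C)=CC[C@H]1c1ccccc1 | intermediate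
17 | [(1R,2S,6R)-2-(2-hydroxyethyl)-3-methyl-6-phenylcyclohex-3-en-1-yl][4-methoxy-6-(methoxymethoxy)-1-benzofuran-7-yl]methanone | COCOc1cc(OC)c2ccoc2c1C(=O)[C@@H]1[C@H](CCO)C(C)=CC[C@H]1c1ccccc1 | intermediate
18 | [(1R,2S,6R)-3-methyl-2-(2-oxoethyl)-6-phenylcyclohex-3-en-1-yl][4-methoxy-6-(methoxymethoxy)-1-benzofuran-7-yl]methanone | COCOc1cc(OC)c2ccoc2c1C(=O)[C@@H]1[C@H](CC=O)C(C)=CC[C@H]1c1ccccc1 | intermediate
19 | [4-methoxy-6-(methoxymethoxy)-1-benzofuran-7-yl][(1R,2S,6R)-3-methyl-2-(3-methylbut-2-en-1-yl)-6-phenylcyclohex-3-en-1-yl]methanone | COCOc1cc(OC)c2ccoc2c1C(=O)[C@@H]1[C@H](CC=C(C)C)C(C)=CC[C@H]1c1ccccc1 | intermediate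
20 | (6-hydroxy-4-methoxy-1-benzofuran-7-yl)[(1R,2S,6R)-3-methyl-2-(3-methylbut-2-en-1-yl)-6-phenylcyclohex-3-en-1-yl]methanone | COc1cc(O)c(C(=O)[C@@H]2[C@H](CC=C(C)C)C(C)=CC[C@H]2c2ccccc2)c2occc12 | target

**Step count and risks**

Total steps: 12. Longest linear sequence: 11 steps (steps 1–3 and 5–12); step 4 is a one-step side branch.

Steps most likely to fail:

1. Step 6. The annulation may stall at the open Michael adduct or the ketol because the ethyl ketone is a reluctant enamine donor. Ring closure may instead run through the side-chain methylene of the diketone. Prolonged warming may erode enantioselectivity through a background addition or cause β-elimination of the silyloxy group. The fallback sets out from 8 and 9 and returns at 12, and it separates the two events. The same amine salt is used at 0–20 °C only until conjugate addition is complete, and Michael adduct 10 is isolated. The ring is then closed in a separate aldol condensation with L-phenylalanine and (+)-camphor-10-sulfonic acid in DMF at 50 °C, a promoter pair established for ethyl-ketone enamines in Robinson annulations, passing through ketol 11 to 12. This detour makes no compound outside the list (F0).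

2. Step 8. Hydride delivery to the C4' hydrazone may not be fully face-selective, which would give the C2' epimer after transposition, and the product epimers cannot be corrected. The aryl ketone may also be reduced in competition. The fallback sets out from 12 and returns at 16. Luche reduction of enone 12 (NaBH4, CeCl3·7H2O, MeOH, −40 °C) should give allylic alcohol F1 with the hydroxyl cis to phenyl, and any epimer can be separated at this stage. Mitsunobu inversion with 4-nitrobenzoic acid (PPh3, DIAD, THF) gives 4-nitrobenzoate F2, and methanolysis (K2CO3, MeOH) gives epimeric alcohol F3. A second Mitsunobu displacement with 2-nitrobenzenesulfonylhydrazide (PPh3, DEAD, N-methylmorpholine, −30 → 23 °C) returns nitrogen to the phenyl face as sulfonylhydrazine F4. On warming this loses the sulfinic acid to give diazene 15, which undergoes the same retro-ene step to 16. Any trans alcohol formed directly in the reduction can be fed straight into the last operation.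

3. Step 2. The oxocarbenium ion may be intercepted by the electron-rich ring of a second molecule (oligomerisation), or the acetal may hydrolyse without ring closure. The fallback sets out from 1 and returns at 4. Iodination of 1 (NIS, MeCN, 0 °C) gives iodophenol F5. Sonogashira coupling with ethynyltrimethylsilane (Pd(PPh3)2Cl2, CuI, Et3N, THF, 50 °C) gives silylalkyne F6. TBAF in THF at 60 °C removes the silyl group to ethynylphenol F7 (not isolated), whose neighbouring phenoxide closes 5-endo-dig onto the alkyne to give 4.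

**Further compounds**

F0 | step 6 | none | none
F1 | step 8 | (1S,4S,5R)-3-{2-[(tert-butyldiphenylsilyl)oxy]ethyl}-4-[4-methoxy-6-(methoxymethoxy)-1-benzofuran-7-carbonyl]-2-methyl-5-phenylcyclohex-2-en-1-ol | COCOc1cc(OC)c2ccoc2c1C(=O)[C@@H]1C(CCO[Si](c2ccccc2)(c2ccccc2)C(C)(C)C)=C(C)[C@@H](O)C[C@H]1c1ccccc1
F2 | step 8 | (1R,4S,5R)-3-{2-[(tert-butyldiphenylsilyl)oxy]ethyl}-4-[4-methoxy-6-(methoxymethoxy)-1-benzofuran-7-carbonyl]-2-methyl-5-phenylcyclohex-2-en-1-yl 4-nitrobenzoate | COCOc1cc(OC)c2ccoc2c1C(=O)[C@@H]1C(CCO[Si](c2ccccc2)(c2ccccc2)C(C)(C)C)=C(C)[C@H](OC(=O)c2ccc(cc2)[N+](=O)[O-])C[C@H]1c1ccccc1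
F3 | step 8 | (1R,4S,5R)-3-{2-[(tert-butyldiphenylsilyl)oxy]ethyl}-4-[4-methoxy-6-(methoxymethoxy)-1-benzofuran-7-carbonyl]-2-methyl-5-phenylcyclohex-2-en-1-ol | COCOc1cc(OC)c2ccoc2c1C(=O)[C@@H]1C(CCO[Si](c2ccccc2)(c2ccccc2)C(C)(C)C)=C(C)[C@H](O)C[C@H]1c1ccccc1
F4 | step 8 | N-[(1S,4S,5R)-3-{2-[(tert-butyldiphenylsilyl)oxy]ethyl}-4-[4-methoxy-6-(methoxymethoxy)-1-benzofuran-7-carbonyl]-2-methyl-5-phenylcyclohex-2-en-1-yl]-2-nitrobenzene-1-sulfonohydrazide | COCOc1cc(OC)c2ccoc2c1C(=O)[C@@H]1C(CCO[Si](c2ccccc2)(c2ccccc2)C(C)(C)C)=C(C)[C@@H](N(N)S(=O)(=O)c2ccccc2[N+](=O)[O-])C[C@H]1c1ccccc1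
F5 | step 2 | 1-(2,6-dihydroxy-3-iodo-4-methoxyphenyl)ethan-1-one | CC(=O)c1c(O)c(I)c(OC)cc1O
F6 | step 2 | 1-{2,6-dihydroxy-4-methoxy-3-[(trimethylsilyl)ethynyl]phenyl}ethan-1-one | CC(=O)c1c(O)c(C#C[Si](C)(C)C)c(OC)cc1O
F7 | step 2 | 1-(3-ethynyl-2,6-dihydroxy-4-methoxyphenyl)ethan-1-one | CC(=O)c1c(O)c(C#C)c(OC)cc1O
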